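Readings and results are calculated from invented constants; the scatter is artificial.

In a one-step world with a single bimolecular step, a flask has one time constant, the inverse of k times the charged concentration. Both charges cut by one factor then give the same curve of shares, with the clock slowed by that factor.

| flask | starting material | coupling partner | time |
|---|---|---|---|
| larch | 0.800 M | 0.640 M |  |
| elm | 1.20 M | 0.640 M |  |
| ash | 0.800 M | 1.30 M |  |
| maple | 0.260 M | 0.210 M | 27 min |

| run | time / min | [target] / M |
|---|---|---|
| larch run | 1.1 | 0.075 |
| larch run | 1.7 | 0.104 |
| larch run | 2.7 | 0.146 |
| larch run | 4.3 | 0.202 |
| larch run | 6.8 | 0.269 |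
| larch run | 11 | 0.334 |
| larch run | 17 | 0.389 |
| larch run | 27 | 0.405 |
| elm run | 1.1 | 0.100 |
| elm run | 1.7 | 0.131 |
| elm run | 2.7 | 0.191 |
| elm run | 4.3 | 0.263 |
| elm run | 6.8 | 0.331 |
| elm run | 11 | 0.395 |
| elm run | 17 | 0.440 |
| elm run | 27 | 0.462 |
| ash run | 1.1 | 0.110 |
| ash run | 1.7 | 0.169 |
| ash run | 2.7 | 0.250 |
| ash run | 4.3 | 0.349 |
| ash run | 6.8 | 0.436 |
| ash run | 11 | 0.533 |
| ash run | 17 | 0.590 |
| ash run | 27 | 0.623 |

(readings scatter by 0.006 M)

- Overall: starting material + coupling partner -> target.
- Constant volume, constant temperature.
- Readings of a species count what is bound in complexes too.
- An order is taken over about fifteen percent of the charge, up and down.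

- order of the initial rate in [starting material], near the charge of the larch run, the rate being that where two percent of its starting material are target (one fixed amount of target, the same in the runs compared)
- order of the initial rate in [coupling partner], near the charge of the larch run, the rate being that where two percent of its starting material are target
- target in the maple run at 27 min, as a share of the starting material charged

At 2.7 min, the readings of target are 0.146 M in the larch run, 0.191 M in the elm run and 0.250 M in the ash run, and these give the ratios of the mean rates since the start. Across these wide steps, this reckoning gives an order of 0.663 in [starting material] and 0.759 in [coupling partner]. Both are below one, and the reckoning below still takes the flask as bimolecular. The maple charge is nearly the larch charge diluted: the ratio is 3.05 for coupling partner and 3.08 for starting material. That last ratio is the stretch, the factor by which dilution slows each bimolecular time constant. So 27 min in the maple run should match 8.78 min in the larch run, between the readings at 6.8 min and 11 min. Linear interpolation there reads [target] as 0.300 M, a share of 37.4%. The weak link is the stretch itself, since a first-order step keeps its time under dilution.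

The forecast gives orders of 0.87 and 0.8 and a maple share of 32%, between 26% and 38%, on the ground that “Relaxation is slower when dilute”. Its share is lower than the one reckoned here.

The simulation gives orders of 0.77 and 0.86 and a maple share of 39.8%, which is 7.8 percentage points above the forecast and 2.4 points above the stretched larch reading.

    starting material + coupling partner ⇌ target (0.2652 L mol⁻¹ min⁻¹, 0.01008 min⁻¹)
    starting material + coupling partner ⇌ idle substrate-reagent adduct, settled at all times (0.7000 L mol⁻¹)
    2 starting material → homo dimer (0.07500 L mol⁻¹ min⁻¹)

The step to homo dimer is bimolecular, so the stretch holds for it: the first half-life of starting material by this step alone is 8.33 min at the larch charge and 25.6 min at the maple charge. The asked 27 min of the maple run is 1.05 times that first half-life. Taking that step away lifts the maple share from 39.8% to 46.9%.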